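**Retrosynthetic overview**

- Feature: ring A is the N-methoxy-4-pyridone (N1, C2, C3, C4, C4a, C8a) and ring B the carbocycle (C4a, C5, C6, C7, C8, C8a). C8a is the ring-A carbon next to nitrogen. C5, the only stereocentre, is stereogenic only because one of two like three-carbon arms on it is tied back to C8a (as C6–C7–C8) while the other is left to become the octyl chain.
- Last disconnection: the octyl chain is cut back to an allyl group (cross-metathesis with hept-1-ene, then hydrogenation).
- Key disconnection: C8–C8a. Ring B is opened to a monocyclic pyridone that carries a CH(allyl)2 group; the forward step adds the C8a–H bond across one of the two enantiotopic allyl arms under nickel/chiral carbene/aluminium catalysis.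
- Earlier disconnections: C4a–C5 (Negishi coupling of a 5-bromopyridone with the secondary alkylzinc from hepta-1,6-dien-4-ol); ring A from maltol (O-methylation, oxidation of the methyl group, exchange of ring O for N–OMe).
- Ring order: ring A first (pyranone to pyridone), ring B second.

Key step: step 9

**Remarks on the chemistry**

- Monocyclic compounds carry pyridone numbering, so C6–H of 12 is the future C8a–H and C5 of 12 is the future C4a; bicyclic compounds carry quinolinone numbering.
- L* is a bulky C2-symmetric carbene, 1,3-bis{2,6-bis[(1R)-1-phenylethyl]-4-methylphenyl}imidazol-2-ylidene or its all-(S) antipode. Which antipode leads to (5S)-13 cannot be predicted and is assumed to be settled in the first runs.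
- The silylation is placed after the O-to-N exchange, so the silyl ether never meets the acidic alkoxyamine salt.

**Route**

Step 1
Reactants: 1 maltol (3-hydroxy-2-methyl-4H-pyran-4-one)
Product: 2 3-methoxy-2-methyl-4H-pyran-4-one
Conditions: MeI, K2CO3, acetone, reflux
Reagents that add atoms: iodomethane (CI)
Why: Williamson O-alkylation of the acidic enolic 3-hydroxyl is routine for maltol and installs the methyl ether that the target carries at C3.

Step 2
Reactants: 2 3-methoxy-2-methyl-4H-pyran-4-one
Product: 3 3-methoxy-4-oxo-4H-pyran-2-carbaldehyde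
Conditions: SeO2, bromobenzene, 150 °C
Reagents that add atoms: selenium dioxide (O=[Se]=O)
Why: Riley oxidation, in which the 2-methyl group, vinylogously activated by the C4 carbonyl, is taken to the aldehyde by ene reaction and [2,3]-shift, as is established for 3-alkoxy-2-methylpyran-4-ones.

Step 3
Reactants: 3 3-methoxy-4-oxo-4H-pyran-2-carbaldehyde
Product: 4 2-(hydroxymethyl)-3-methoxy-4H-pyran-4-one
Conditions: NaBH4, MeOH, −10 to 0 °C
Reagents that add atoms: none
Why: Chemoselective hydride reduction, since NaBH4 in the cold reduces the aldehyde much faster than the cross-conjugated vinylogous-ester carbonyl of the pyranone.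

Step 4
Reactants: 4 2-(hydroxymethyl)-3-methoxy-4H-pyran-4-one; 5 O-methylhydroxylamine hydrochloride
Product: 6 2-(hydroxymethyl)-1,3-dimethoxypyridin-4(1H)-one
Conditions: 5 (3 equiv), pyridine, 80 °C
Reagents that add atoms: none
Why: Pyranone-to-pyridone exchange (addition of the nucleophile, ring opening, ring closure), in which the alkoxyamine nitrogen adds to unsubstituted C6, the ring opens to an enaminone and the nitrogen condenses with the C2 carbonyl carbon with loss of water, as 4-pyranones do with primary amines and with hydroxylamine.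

Step 5
Reactants: 6 2-(hydroxymethyl)-1,3-dimethoxypyridin-4(1H)-one
Product: 7 2-{[tert-butyl(dimethyl)silyl]oxymethyl}-1,3-dimethoxypyridin-4(1H)-one
Conditions: TBSCl, imidazole, DMF, 0 °C to rt
Reagents that add atoms: tert-butyldimethylsilyl chloride (CC(C)(C)[Si](C)(C)Cl)
Why: Standard silylation of the primary alcohol gives an ether that is inert to the organozinc, AlMe3, ruthenium and rhodium reagents of the later steps.

Step 6
Reactants: 7 2-{[tert-butyl(dimethyl)silyl]oxymethyl}-1,3-dimethoxypyridin-4(1H)-one
Product: 8 5-bromo-2-{[tert-butyl(dimethyl)silyl]oxymethyl}-1,3-dimethoxypyridin-4(1H)-one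
Conditions: NBS, MeCN, 0 °C to rt
Reagents that add atoms: N-bromosuccinimide (O=C1CCC(=O)N1Br)
Why: Electrophilic bromination of the vinylogous amide at its nucleophilic α-carbon C5, the only open position of that kind because C3 carries the methoxy group and C6 next to nitrogen is electron-poor.

Step 7
Reactants: 9 hepta-1,6-dien-4-ol
Product: 10 4-iodohepta-1,6-diene
Conditions: I2, PPh3, imidazole, CH2Cl2, 0 °C to rt
Reagents that add atoms: iodine (II)
Why: Appel-type iodination converts the secondary homoallylic alcohol into the iodide by SN2 displacement of the alkoxyphosphonium intermediate, and the carbon is not stereogenic, so inversion is of no consequence.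

Step 8
Reactants: 8 5-bromo-2-{[tert-butyl(dimethyl)silyl]oxymethyl}-1,3-dimethoxypyridin-4(1H)-one; 10 4-iodohepta-1,6-diene
Product: 12 2-{[tert-butyl(dimethyl)silyl]oxymethyl}-5-(hepta-1,6-dien-4-yl)-1,3-dimethoxypyridin-4(1H)-one, via hepta-1,6-dien-4-ylzinc iodide 11 (not isolated)
Conditions: 10, Zn dust, LiCl, THF, 25 °C; then 8, Pd(OAc)2 (2 mol%), CPhos (4 mol%), THF/toluene, 25 °C
Reagents that add atoms: none
Why: Negishi coupling, in which zinc inserts into the secondary C–I bond with LiCl assistance and the palladium catalyst with the bulky biaryl phosphine CPhos couples secondary alkylzinc halides with heteroaryl bromides by fast reductive elimination, which limits β-hydride elimination and chain isomerisation.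

Step 9
Reactants: 12 2-{[tert-butyl(dimethyl)silyl]oxymethyl}-5-(hepta-1,6-dien-4-yl)-1,3-dimethoxypyridin-4(1H)-one
Product: 13 (5S)-2-{[tert-butyl(dimethyl)silyl]oxymethyl}-1,3-dimethoxy-5-(prop-2-en-1-yl)-5,6,7,8-tetrahydroquinolin-4(1H)-one
Conditions: Ni(cod)2 (10 mol%), L* (10 mol%), AlMe3 (40 mol%), toluene, 70 °C
Reagents that add atoms: none
Why: Proposed new method: AlMe3 binds the C4 carbonyl oxygen of 12 and gives the ring pyridinium character, so that the C6–H bond (the future C8a–H, the only ring C–H and the one next to nitrogen) can be passed, inside a zerovalent nickel–carbene complex that holds one allyl alkene, onto the internal alkene carbon by ligand-to-ligand hydrogen transfer; the resulting seven-membered aryl(alkyl)nickel species, with nickel on the terminal carbon, reductively eliminates to form C8–C8a. The closest known reaction type is the nickel/N-heterocyclic carbene/aluminium Lewis acid annulation of pyridones with tethered alkenes, which is endo-selective and enantioselective with bulky chiral carbenes but has so far told alkene faces apart, not two enantiotopic alkenes. Ring B closes in the 6-endo (anti-Markovnikov) mode, because the bulky carbene disfavours the branched secondary alkylnickel that would lead to the five-membered exo product, and the two-atom tether matches the tether length that gives six-membered rings in the known annulations. C5 becomes the stereocentre through the choice of which allyl arm is tied back, and that choice is expected to be made in the chiral pocket of L*, where only one of the two diastereomeric alkene complexes keeps the spectator allyl arm clear of the flanking aryl groups; the product has the spatial arrangement of the target's 5R centre and is named 5S only because allyl outranks C6. The step needs selection between the arms, endo regioselectivity and survival of the N–OMe bond towards zerovalent nickel; the single available C–H bond, the tether length and the moderate temperature are meant to secure these, and once C8a is substituted a second cyclisation is impossible.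

Step 10
Reactants: 13 (5S)-2-{[tert-butyl(dimethyl)silyl]oxymethyl}-1,3-dimethoxy-5-(prop-2-en-1-yl)-5,6,7,8-tetrahydroquinolin-4(1H)-one; 14 hept-1-ene
Product: 15 (5S)-2-{[tert-butyl(dimethyl)silyl]oxymethyl}-1,3-dimethoxy-5-[(2E)-oct-2-en-1-yl]-5,6,7,8-tetrahydroquinolin-4(1H)-one (E/Z mixture expected, E drawn)
Conditions: 14 (8 equiv), second-generation Grubbs catalyst RuCl2(=CHPh)(PCy3)(H2IMes) (5 mol%), 1,4-benzoquinone (10 mol%), CH2Cl2, 40 °C
Reagents that add atoms: none
Why: Olefin cross-metathesis of two terminal alkenes, driven by excess hept-1-ene and loss of ethene, extends the allyl group to the eight-carbon chain without touching C5, and the alkene geometry is irrelevant because the alkene is hydrogenated next.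

Step 11
Reactants: 15 (5S)-2-{[tert-butyl(dimethyl)silyl]oxymethyl}-1,3-dimethoxy-5-[(2E)-oct-2-en-1-yl]-5,6,7,8-tetrahydroquinolin-4(1H)-one
Product: 16 (5R)-2-{[tert-butyl(dimethyl)silyl]oxymethyl}-1,3-dimethoxy-5-octyl-5,6,7,8-tetrahydroquinolin-4(1H)-one
Conditions: H2 (1–4 atm), RhCl(PPh3)3 (10 mol%), toluene/EtOH, 25–40 °C
Reagents that add atoms: none
Why: Homogeneous hydrogenation with RhCl(PPh3)3 saturates the unhindered disubstituted alkene without hydrogenolysis of the N–OMe bond or reduction of the pyridone ring, which heterogeneous palladium or platinum catalysts would endanger; the descriptor changes to 5R only because octyl ranks below C6.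

Step 12
Reactants: 16 (5R)-2-{[tert-butyl(dimethyl)silyl]oxymethyl}-1,3-dimethoxy-5-octyl-5,6,7,8-tetrahydroquinolin-4(1H)-one
Product: 17 (5R)-2-(hydroxymethyl)-1,3-dimethoxy-5-octyl-5,6,7,8-tetrahydroquinolin-4(1H)-one
Conditions: Bu4NF, THF, 0 °C
Reagents that add atoms: none
Why: Fluoride-induced desilylation frees the primary alcohol under conditions that leave the N–OMe bond and the C5 stereocentre, which has no acidic hydrogen, unchanged.

**Compound list**

1 | maltol (3-hydroxy-2-methyl-4H-pyran-4-one) | Cc1occc(=O)c1O | starting material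
2 | 3-methoxy-2-methyl-4H-pyran-4-one | Cc1occc(=O)c1OC | intermediate
3 | 3-methoxy-4-oxo-4H-pyran-2-carbaldehyde | O=Cc1occc(=O)c1OC | intermediate
4 | 2-(hydroxymethyl)-3-methoxy-4H-pyran-4-one | OCc1occc(=O)c1OC | intermediate
5 | O-methylhydroxylamine hydrochloride | CON.Cl | starting material
6 | 2-(hydroxymethyl)-1,3-dimethoxypyridin-4(1H)-one | COn1ccc(=O)c(OC)c1CO | intermediate
7 | 2-{[tert-butyl(dimethyl)silyl]oxymethyl}-1,3-dimethoxypyridin-4(1H)-one | COn1ccc(=O)c(OC)c1CO[Si](C)(C)C(C)(C)C | intermediate
8 | 5-bromo-2-{[tert-butyl(dimethyl)silyl]oxymethyl}-1,3-dimethoxypyridin-4(1H)-one | COn1cc(Br)c(=O)c(OC)c1CO[Si](C)(C)C(C)(C)C | intermediate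
9 | hepta-1,6-dien-4-ol | C=CCC(O)CC=C | starting material
10 | 4-iodohepta-1,6-diene | C=CCC(I)CC=C | intermediate
11 | hepta-1,6-dien-4-ylzinc iodide (not isolated) | C=CCC([Zn]I)CC=C | intermediate
12 | 2-{[tert-butyl(dimethyl)silyl]oxymethyl}-5-(hepta-1,6-dien-4-yl)-1,3-dimethoxypyridin-4(1H)-one | C=CCC(CC=C)c1cn(OC)c(CO[Si](C)(C)C(C)(C)C)c(OC)c1=O | intermediate
13 | (5S)-2-{[tert-butyl(dimethyl)silyl]oxymethyl}-1,3-dimethoxy-5-(prop-2-en-1-yl)-5,6,7,8-tetrahydroquinolin-4(1H)-one | C=CC[C@@H]1CCCc2c1c(=O)c(OC)c(CO[Si](C)(C)C(C)(C)C)n2OC | intermediate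
14 | hept-1-ene | C=CCCCCC | starting material
15 | (5S)-2-{[tert-butyl(dimethyl)silyl]oxymethyl}-1,3-dimethoxy-5-[(2E)-oct-2-en-1-yl]-5,6,7,8-tetrahydroquinolin-4(1H)-one | CCCCC/C=C/C[C@@H]1CCCc2c1c(=O)c(OC)c(CO[Si](C)(C)C(C)(C)C)n2OC | intermediate
16 | (5R)-2-{[tert-butyl(dimethyl)silyl]oxymethyl}-1,3-dimethoxy-5-octyl-5,6,7,8-tetrahydroquinolin-4(1H)-one | CCCCCCCC[C@@H]1CCCc2c1c(=O)c(OC)c(CO[Si](C)(C)C(C)(C)C)n2OC | intermediate
17 | (5R)-2-(hydroxymethyl)-1,3-dimethoxy-5-octyl-5,6,7,8-tetrahydroquinolin-4(1H)-one | CCCCCCCC[C@@H]1CCCc2c1c(=O)c(OC)c(CO)n2OC | target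

**Step count and risks**

Total step count: 12. Longest linear sequence: 11 steps (steps 1–6 and 8–12, from maltol); step 7 is the one-step side branch.

Steps most likely to fail:

1. Step 9 (proposed new method). The chiral pocket may not tell the two allyl arms apart well enough, the closure may leak into the exo mode, or zerovalent nickel may insert into or reductively cleave the N–OMe bond before C–H transfer. The fallback keeps the desymmetrisation of the two arms but closes ring B by known metathesis chemistry and avoids nickel.
   - It sets out from 12, which is zincated at C6 (the C–H next to nitrogen) with TMPZnCl·LiCl in THF at 25 °C to give {6-{[tert-butyl(dimethyl)silyl]oxymethyl}-3-(hepta-1,6-dien-4-yl)-1,5-dimethoxy-4-oxo-1,4-dihydropyridin-2-yl}zinc chloride F1, not isolated.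
   - Negishi coupling of this zinc species with vinyl bromide [Pd(dba)2, tri(2-furyl)phosphine] gives 2-{[tert-butyl(dimethyl)silyl]oxymethyl}-6-ethenyl-5-(hepta-1,6-dien-4-yl)-1,3-dimethoxypyridin-4(1H)-one F2.
   - Enantioselective desymmetrising ring-closing metathesis of this triene joins the vinyl group to one allyl arm. The catalyst is a chiral molybdenum imido alkylidene, Mo(=N-2,6-iPr2C6H3)(=CHCMe2Ph)(diolate) with diolate = (S)- or (R)-3,3′-di-tert-butyl-5,5′,6,6′-tetramethylbiphenyl-2,2′-diolate, in benzene at 25 °C. The product should be (5R)-2-{[tert-butyl(dimethyl)silyl]oxymethyl}-1,3-dimethoxy-5-(prop-2-en-1-yl)-5,6-dihydroquinolin-4(1H)-one F3, with a C7=C8 alkene in ring B.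
   - Cross-metathesis of the remaining allyl group with 14 (second-generation Grubbs catalyst, CH2Cl2, 40 °C) gives (5R)-2-{[tert-butyl(dimethyl)silyl]oxymethyl}-1,3-dimethoxy-5-[(2E)-oct-2-en-1-yl]-5,6-dihydroquinolin-4(1H)-one F4.
   - Hydrogenation of both alkenes with H2 and RhCl(PPh3)3 comes back to the route at 16.

2. Step 8. The secondary alkylpalladium intermediate has allylic β-hydrogens, so β-hydride elimination to a conjugated triene, with reduced or chain-isomerised pyridone by-products, may outrun reductive elimination. The fallback makes the C5–C bond without an organozinc reagent and without palladium. It sets out from 9, which is converted (CBr4, PPh3, CH2Cl2, 0 °C) into 4-bromohepta-1,6-diene F5. This is joined to bromide 8 by nickel-catalysed reductive cross-electrophile coupling [NiBr2(dme), 4,4′-di-tert-butyl-2,2′-bipyridine, Zn dust, NaI, DMA, 60 °C], in which the secondary alkyl radical is captured by an arylnickel species. The product is 12.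

3. Step 4. The weakly nucleophilic alkoxyamine may add too slowly to C6 of the pyranone, or the ring-opened adduct may stall before closing to the pyridone. The fallback builds the N–OMe unit in two stages. It sets out from 4, which with hydroxylamine hydrochloride in pyridine at 80 °C undergoes the established pyranone to N-hydroxypyridone exchange to give 1-hydroxy-2-(hydroxymethyl)-3-methoxypyridin-4(1H)-one F6. Chemoselective O-methylation of the acidic N–OH group (MeI, K2CO3, DMF, 25 °C), which leaves the far less acidic primary alcohol alone, comes back to the route at 6.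

**Further compounds**

F1 | step 9 | {6-{[tert-butyl(dimethyl)silyl]oxymethyl}-3-(hepta-1,6-dien-4-yl)-1,5-dimethoxy-4-oxo-1,4-dihydropyridin-2-yl}zinc chloride | C=CCC(CC=C)c1c([Zn]Cl)n(OC)c(CO[Si](C)(C)C(C)(C)C)c(OC)c1=O
F2 | step 9 | 2-{[tert-butyl(dimethyl)silyl]oxymethyl}-6-ethenyl-5-(hepta-1,6-dien-4-yl)-1,3-dimethoxypyridin-4(1H)-one | C=CCC(CC=C)c1c(C=C)n(OC)c(CO[Si](C)(C)C(C)(C)C)c(OC)c1=O
F3 | step 9 | (5R)-2-{[tert-butyl(dimethyl)silyl]oxymethyl}-1,3-dimethoxy-5-(prop-2-en-1-yl)-5,6-dihydroquinolin-4(1H)-one | C=CC[C@@H]1CC=Cc2c1c(=O)c(OC)c(CO[Si](C)(C)C(C)(C)C)n2OC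
F4 | step 9 | (5R)-2-{[tert-butyl(dimethyl)silyl]oxymethyl}-1,3-dimethoxy-5-[(2E)-oct-2-en-1-yl]-5,6-dihydroquinolin-4(1H)-one | CCCCC/C=C/C[C@@H]1CC=Cc2c1c(=O)c(OC)c(CO[Si](C)(C)C(C)(C)C)n2OC
F5 | step 8 | 4-bromohepta-1,6-diene | C=CCC(Br)CC=C
F6 | step 4 | 1-hydroxy-2-(hydroxymethyl)-3-methoxypyridin-4(1H)-one | OCc1c(OC)c(=O)ccn1O
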